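The ratio of D at 5.00 min to D at 12.0 min in Tuesday's run is 2.10, and its natural logarithm over the time between them is what I call the tail constant, 0.106 min⁻¹, the pseudo-first-order constant of D after the start.

| setting | Tuesday's | Saturday's | Thursday's | flask |
|---|---|---|---|---|
| D | 1.1 M | 1.8 M | 0.80 M | 0.80 M |
| Z | 0.024 M | 0.024 M | 0.024 M | 0.0240 M |
| J | 5.9 mM | 5.9 mM | 12 mM | 5.9 mM |
| remark | run made earlier | run made earlier | run made earlier |  |
| time |  |  |  | 20 min |

| run | time / min | D / % | Q / % | G / % |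
|---|---|---|---|---|
| Tuesday's | 2.50 | 84.0 | 6.2 | 9.4 |
| Tuesday's | 5.00 | 66.4 | 20.1 | 13.4 |
| Tuesday's | 8.00 | 48.7 | 35.5 | 15.7 |
| Tuesday's | 10.0 | 39.2 | 43.8 | 16.2 |
| Tuesday's | 12.0 | 31.6 | 51.6 | 16.7 |
| Saturday's | 2.50 | 81.6 | 9.8 | 9.1 |
| Saturday's | 5.00 | 63.3 | 27.9 | 11.5 |
| Saturday's | 8.00 | 44.5 | 43.5 | 11.0 |
| Saturday's | 10.0 | 36.6 | 54.1 | 11.4 |
| Saturday's | 12.0 | 29.0 | 59.9 | 10.0 |
| Thursday's | 1.00 | 92.6 | 0.8 | 6.6 |
| Thursday's | 2.00 | 80.5 | 5.0 | 14.5 |
| Thursday's | 3.00 | 69.0 | 11.4 | 20.0 |
| Thursday's | 6.00 | 40.0 | 30.7 | 30.6 |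
| Thursday's | 12.0 | 12.9 | 52.2 | 35.7 |

(scatter of a reading: 0.5 percentage points)

- a species is counted by the D in it: one Q counts as two
- the numbers in the tables scatter by 0.5 percentage points (one standard deviation)

* the species that holds most of what was charged as D, at 20 min (G / Q / D)
* the largest share itself, whichever of these holds it, in percent of the D charged

Now I draw this flask, in percent of the D charged. D starts steeply: Tuesday's run loses 16 percentage points in 2.50 min. G has a knee. Tuesday's run ends at 16.7 % of its D, which is 0.184 M, and Saturday's ends at 0.180 M, so I take that concentration as the level here, 23.0 % of 0.80 M. Q is the remainder, as Tuesday's last row sums to 99.9 %. In Tuesday's run Q crosses G between two readings: it is lower than G at 2.50 min, 6.2 % against 9.4 %, and higher at 5.00 min, 20.1 % against 13.4 %, so I draw the crossing in this flask early too, while G is still climbing. At 20 min the closed form c_D(t) = c_D(t₀)·exp(−k(t − t₀)), run from Tuesday's last reading, gives D 13.5 %, which leaves Q 63.5 %, more than either other species.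

The forecast says Q with 64 %: “Q has a lag, then takes over as the main product”. It stands on the same readings as my curve, so their nearness is no check.

Q holds most, 62.6 %, with D at 16.8 %.

    D + E → G + E, rate k1*[E]*[D] (k = 0.184 L mol⁻¹ s⁻¹)
    D + G → Q (k = 0.00462 L mol⁻¹ s⁻¹)
    D + J → E + G (k = 0.0320 L mol⁻¹ s⁻¹)
    E + Z → L (k = 0.0161 L mol⁻¹ s⁻¹)

At 20 min the flask uses D in making G at 0.93 of the rate at which it uses D in making Q. Between 10.0 min and 20 min its D falls with a constant of 0.0931 min⁻¹, against 0.106 min⁻¹. The forecast's choice fails in the neighbour charged with 0.20 M of D: 0.106 min⁻¹ gives 13.5 % there, but D stands at 28.9 % and G holds most, 41.9 %.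

The earlier runs and the new flask are simulated with constants of no real substance; noise was put on by code.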